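**Plan**

- Feature: in the oxolane (O1, C2 guaiacyl-bearing, C3 carrying hydroxymethyl carbon C6, C4 carrying benzylic carbon C7, C5) C7 sits on C4 cis to the C6 arm and C5 is bonded to O1. C4=C5 can therefore be an enol ether that takes up C7 as a carbene from a C6-bound zinc carbenoid.
- Cuts, in retrosynthetic order: C7–aryl (sp3–sp2 coupling of a C7 iodide); C5–H and the temporary C5–C7 bond (acetal reduction, iodonium opening of a 2-oxabicyclo[3.1.0]hexane); C4–C7 with C5–C7 (cyclopropanation); C4=C5 (metathesis); O1–C5 (O-vinylation); C2–C3 (allylboration of O-pivaloylvanillin).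
- Forward order: the C2–C3 chain is joined first, the oxolane is closed as a 2,3-dihydrofuran, the cyclopropane is fused on and opened again, and the veratryl ring is attached last.
- Stereochemistry: C2 and C3 come from a catalyst-controlled anti allylboration (E-boronate, chiral phosphoric acid); C4 comes from hydroxyl-directed CH2 transfer; C5 is not stereogenic in the target.

Key step: step 7

Remarks on the chemistry: the methyl acetal from the cyclopropane opening is carried as a mixture of C5 anomers, because C5 becomes CH2 one step later. The C5 oxocarbenium cation arises in step 9 and again in step 10 with different counter-ions, and each is listed as the ion pair formed in that flask. The (S)-configured phosphoric acid is assumed to direct the boronate to the Si face of the aldehyde, following the accepted model for this catalyst class; the mirror-image acid would be used if the opposite sense were found. The (E)-silyloxypropenyl pinacol boronate is taken as a catalogue reagent.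

**Step 1**
Reactants: 1 vanillin; 2 pivaloyl chloride
Product: 3 4-formyl-2-methoxyphenyl 2,2-dimethylpropanoate (O-pivaloylvanillin)
Conditions: Et3N, 4-(dimethylamino)pyridine (cat.), CH2Cl2, 0 °C → rt
Reagents that add atoms: pivaloyl chloride, CC(C)(C)C(=O)Cl
Why: Routine O-acylation of a phenol with an acid chloride; the hindered aryl ester masks the phenol through the zinc, iodonium and Lewis-acid steps and lowers the donor strength of the ring toward ionisation of the later C2–O1 benzylic bond.

**Step 2**
Reactants: 4 (E)-tert-butyldimethyl{[3-(4,4,5,5-tetramethyl-1,3,2-dioxaborolan-2-yl)prop-2-en-1-yl]oxy}silane; 5 bromochloromethane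
Product: 7 (E)-tert-butyldimethyl{[4-(4,4,5,5-tetramethyl-1,3,2-dioxaborolan-2-yl)but-2-en-1-yl]oxy}silane, via lithium boronate complex 6 (not isolated)
Conditions: BrCH2Cl, n-BuLi, THF, −78 °C → rt
Reagents that add atoms: bromochloromethane, ClCBr
Why: Matteson homologation, in which chloromethyllithium made in the flask adds to boron and 1,2-migration of the alkenyl group with loss of chloride inserts CH2 into the C–B bond with retention of the E geometry that later fixes the anti relationship.

**Step 3**
Reactants: 3 O-pivaloylvanillin; 7 (E)-allylboronate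
Product: 9 4-[(1S,2R)-2-{[tert-butyl(dimethyl)silyl]oxymethyl}-1-hydroxybut-3-en-1-yl]-2-methoxyphenyl 2,2-dimethylpropanoate (anti homoallylic alcohol), via O-boryl ether 8 (not isolated)
Conditions: (S)-3,3'-bis(2,4,6-triisopropylphenyl)-1,1'-binaphthyl-2,2'-diyl hydrogen phosphate [(S)-TRIP] (5 mol%), 4 Å MS, toluene, −30 °C; aq. NaHCO3
Reagents that add atoms: allylboronate 7, CC(C)(C)[Si](C)(C)OC/C=C/CB1OC(C)(C)C(C)(C)O1
Why: Chiral phosphoric acid-catalysed allylboration through a closed Zimmerman–Traxler chair, in which the E geometry of the boronate should place the silyloxymethyl group equatorial and give the anti product, while the acid bound to the boronate oxygen should select the Si face of the aldehyde, setting C2 of the future oxolane as S and C3 as R.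

**Step 4**
Reactants: 9 anti homoallylic alcohol; 10 vinyl acetate
Product: 11 4-[(1S,2R)-2-{[tert-butyl(dimethyl)silyl]oxymethyl}-1-(ethenyloxy)but-3-en-1-yl]-2-methoxyphenyl 2,2-dimethylpropanoate
Conditions: [Ir(cod)Cl]2 (2 mol%), Na2CO3 (1 equiv), vinyl acetate (3 equiv), toluene, 100 °C
Reagents that add atoms: vinyl acetate, C=COC(C)=O
Why: Iridium-catalysed transfer vinylation of a secondary alcohol from vinyl acetate, run with a mild carbonate base that should spare the aryl pivalate and the silyl ether; no stereocentre is touched.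

**Step 5**
Reactants: 11 vinyl ether diene
Product: 12 4-[(2S,3R)-3-{[tert-butyl(dimethyl)silyl]oxymethyl}-2,3-dihydrofuran-2-yl]-2-methoxyphenyl 2,2-dimethylpropanoate
Conditions: second-generation Grubbs catalyst RuCl2(=CHPh)(H2IMes)(PCy3) (5 mol%), toluene, 70 °C, argon sparge
Reagents that add atoms: none
Why: Enol ether–olefin ring-closing metathesis, in which the ruthenium alkylidene should load on the monosubstituted alkene and close onto the vinyl ether to form the five-membered cyclic enol ether with loss of ethylene, leaving C2 and C3 untouched.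

**Step 6**
Reactants: 12 silyl-protected dihydrofuran
Product: 13 4-[(2S,3R)-3-(hydroxymethyl)-2,3-dihydrofuran-2-yl]-2-methoxyphenyl 2,2-dimethylpropanoate
Conditions: Bu4NF, AcOH (1:1), THF, 0 °C → rt
Reagents that add atoms: none
Why: Fluoride cleavage of the primary silyl ether, buffered with acetic acid so that the medium stays near neutral and neither the aryl pivalate nor the acid-labile enol ether should suffer.

**Step 7**
Reactants: 13 trans-(2-aryl-2,3-dihydrofuran-3-yl)methanol; 14 diiodomethane
Product: 16 4-[(1R,3S,4R,5R)-4-(hydroxymethyl)-2-oxabicyclo[3.1.0]hexan-3-yl]-2-methoxyphenyl 2,2-dimethylpropanoate (cyclopropane CH2 cis to the hydroxymethyl arm and trans to the aryl group), via iodomethylzinc alkoxide 15 (not isolated)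
Conditions: Et2Zn (5 equiv), CH2I2 (10 equiv), CH2Cl2, −10 → 0 °C; sat. aq. NaHCO3, aq. KNaC4H4O6 (potassium sodium tartrate)
Reagents that add atoms: diiodomethane, ICI
Why: Et2Zn should deprotonate the C6 hydroxyl and exchange with CH2I2 to place an iodomethylzinc carbenoid on that alkoxide (15), which then transfers CH2 to the electron-rich C4=C5 enol ether through the concerted butterfly transition state of the Simmons–Smith reaction in its Furukawa form, making C4–C7 and C5–C7 together. The closest known reaction type is the hydroxyl-directed Simmons–Smith cyclopropanation of glycals and of cyclic homoallylic alcohols. The three-membered ring closes by a concerted, stereospecific syn [2+1] addition, so its fusion to the oxolane can only be cis. Both new centres (C4 and C5 of the oxolane, C5 and C1 of the bicycle) are fixed by the face of attack, which is chosen by the zinc alkoxide of C6 on C3, so that C7 should end up cis to C6. The step needs facial selectivity only, since the enol ether is the sole alkene, and this is secured by intramolecular delivery from the C6 alkoxide, reinforced by the C2 aryl group lying on the opposite face. C2 and C3 are not involved, and the excess of Et2Zn keeps the medium free of protic acid that would open the cyclopropyl ether.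

**Step 8**
Reactants: 16 cyclopropanated alcohol; 17 acetic anhydride
Product: 18 [(1R,3S,4R,5R)-3-(3-methoxy-4-pivaloyloxyphenyl)-2-oxabicyclo[3.1.0]hexan-4-yl]methyl acetate
Conditions: Ac2O, pyridine, 4-(dimethylamino)pyridine (cat.), CH2Cl2, 0 °C → rt
Reagents that add atoms: acetic anhydride, CC(=O)OC(C)=O
Why: Standard base-mediated acetylation that leaves the cyclopropyl ether alone and caps the C6 hydroxyl, so that it cannot enter acetal exchange at C5 in the next two steps and reroute the ring through its own oxygen.

**Step 9**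
Reactants: 18 cyclopropyl acetate; 19 N-iodosuccinimide; 20 methanol
Product: 22 4-[(2S,3R,4R)-3-(acetoxymethyl)-4-(iodomethyl)-5-methoxyoxolan-2-yl]-2-methoxyphenyl 2,2-dimethylpropanoate (mixture of C5 anomers), via oxocarbenium succinimidate ion pair 21 (not isolated)
Conditions: NIS (1.3 equiv), MeOH/CH2Cl2 (1:1), 0 °C → rt, dark; aq. Na2S2O3
Reagents that add atoms: N-iodosuccinimide, O=C1CCC(=O)N1I; methanol, CO
Why: Electrophilic opening of a donor-activated cyclopropane as known for cyclopropanated glycals, in which iodonium from NIS should attack the CH2 carbon C7 while the O1 lone pair pushes out the C5–C7 bond to give the C5 oxocarbenium cation, paired at first with succinimidate (21) and then trapped at C5 by methanol with the proton passing to succinimidate; the C4–C7 bond is not broken, so the C4 configuration is kept.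

**Step 10**
Reactants: 22 iodomethyl methyl acetal
Product: 24 4-[(2S,3R,4R)-3-(acetoxymethyl)-4-(iodomethyl)oxolan-2-yl]-2-methoxyphenyl 2,2-dimethylpropanoate, via oxocarbenium methoxytrifluoroborate ion pair 23 (not isolated)
Conditions: Et3SiH (5 equiv), BF3·OEt2 (2 equiv), CH2Cl2, −78 → −40 °C; sat. aq. NaHCO3
Reagents that add atoms: none
Why: Lewis-acid-mediated ionic reduction of an acetal, in which BF3 should abstract the C5 methoxy group to give the same C5 oxocarbenium cation as in step 9, now paired with methoxytrifluoroborate (23), and triethylsilane delivers hydride to C5 while the methoxide passes to silicon, so both anomers converge on the CH2 compound; the primary iodide and both esters are inert, and ionisation of the C2–O1 bond is disfavoured at low temperature by the acylated, less donating aryl ring.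

**Step 11**
Reactants: 24 primary iodide; 25 4-iodo-1,2-dimethoxybenzene
Product: 26 4-[(2S,3R,4R)-3-(acetoxymethyl)-4-(3,4-dimethoxybenzyl)oxolan-2-yl]-2-methoxyphenyl 2,2-dimethylpropanoate
Conditions: NiBr2(dme) (10 mol%), 4,4'-di-tert-butyl-2,2'-bipyridine (10 mol%), Zn dust (2 equiv), pyridine (10 mol%), DMA, 60 °C
Reagents that add atoms: 4-iodo-1,2-dimethoxybenzene, COc1ccc(I)cc1OC
Why: Nickel-catalysed reductive cross-electrophile coupling, in which the aryl iodide should add oxidatively to zerovalent nickel, the C7 radical formed from the alkyl iodide is captured by the divalent arylnickel species, and reductive elimination forms C7–aryl while zinc turns the catalyst over; the radical sits on the exocyclic CH2, so no stereocentre is at risk, and the esters and the aryl C–O bond of the pivalate are inert to bipyridine–nickel at this temperature.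

**Step 12**
Reactants: 26 acetate pivalate diester
Product: 27 4'-O-methyllariciresinol, 4-[(2S,3R,4R)-4-(3,4-dimethoxybenzyl)-3-(hydroxymethyl)oxolan-2-yl]-2-methoxyphenol
Conditions: NaOMe (3 equiv), MeOH, 0 °C → rt, argon; AcOH quench
Reagents that add atoms: none
Why: Zemplén-type transesterification, in which methoxide should cleave the primary acetate and the aryl pivalate (phenoxide leaving group) in one operation under basic conditions that leave the benzylic ether and all three stereocentres untouched and avoid the acid that could ionise C2.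

**Compound list**

1 | vanillin | COc1cc(C=O)ccc1O | starting material
2 | pivaloyl chloride | CC(C)(C)C(=O)Cl | starting material
3 | 4-formyl-2-methoxyphenyl 2,2-dimethylpropanoate | COc1cc(C=O)ccc1OC(=O)C(C)(C)C | intermediate
4 | (E)-tert-butyldimethyl{[3-(4,4,5,5-tetramethyl-1,3,2-dioxaborolan-2-yl)prop-2-en-1-yl]oxy}silane | CC(C)(C)[Si](C)(C)OC/C=C/B1OC(C)(C)C(C)(C)O1 | starting material
5 | bromochloromethane | ClCBr | starting material
6 | lithium (chloromethyl)[(E)-3-(tert-butyldimethylsilyloxy)prop-1-enyl]pinacolatoborate (formed in the flask) | [Li+].ClC[B-]1(/C=C/CO[Si](C)(C)C(C)(C)C)OC(C)(C)C(C)(C)O1 | intermediate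
7 | (E)-tert-butyldimethyl{[4-(4,4,5,5-tetramethyl-1,3,2-dioxaborolan-2-yl)but-2-en-1-yl]oxy}silane | CC(C)(C)[Si](C)(C)OC/C=C/CB1OC(C)(C)C(C)(C)O1 | intermediate
8 | O-(pinacolatoboryl) ether of alcohol 9, (1S,2R) (formed in the flask) | COc1cc([C@@H](OB2OC(C)(C)C(C)(C)O2)[C@@H](CO[Si](C)(C)C(C)(C)C)C=C)ccc1OC(=O)C(C)(C)C | intermediate
9 | 4-[(1S,2R)-2-{[tert-butyl(dimethyl)silyl]oxymethyl}-1-hydroxybut-3-en-1-yl]-2-methoxyphenyl 2,2-dimethylpropanoate | COc1cc([C@@H](O)[C@@H](CO[Si](C)(C)C(C)(C)C)C=C)ccc1OC(=O)C(C)(C)C | intermediate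
10 | vinyl acetate | C=COC(C)=O | starting material
11 | 4-[(1S,2R)-2-{[tert-butyl(dimethyl)silyl]oxymethyl}-1-(ethenyloxy)but-3-en-1-yl]-2-methoxyphenyl 2,2-dimethylpropanoate | COc1cc([C@@H](OC=C)[C@@H](CO[Si](C)(C)C(C)(C)C)C=C)ccc1OC(=O)C(C)(C)C | intermediate
12 | 4-[(2S,3R)-3-{[tert-butyl(dimethyl)silyl]oxymethyl}-2,3-dihydrofuran-2-yl]-2-methoxyphenyl 2,2-dimethylpropanoate | COc1cc([C@H]2OC=C[C@@H]2CO[Si](C)(C)C(C)(C)C)ccc1OC(=O)C(C)(C)C | intermediate
13 | 4-[(2S,3R)-3-(hydroxymethyl)-2,3-dihydrofuran-2-yl]-2-methoxyphenyl 2,2-dimethylpropanoate | COc1cc([C@H]2OC=C[C@@H]2CO)ccc1OC(=O)C(C)(C)C | intermediate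
14 | diiodomethane | ICI | starting material
15 | iodomethylzinc alkoxide of 13 (formed in the flask) | COc1cc([C@H]2OC=C[C@@H]2CO[Zn]CI)ccc1OC(=O)C(C)(C)C | intermediate
16 | 4-[(1R,3S,4R,5R)-4-(hydroxymethyl)-2-oxabicyclo[3.1.0]hexan-3-yl]-2-methoxyphenyl 2,2-dimethylpropanoate | COc1cc([C@H]2O[C@@H]3C[C@@H]3[C@@H]2CO)ccc1OC(=O)C(C)(C)C | intermediate
17 | acetic anhydride | CC(=O)OC(C)=O | starting material
18 | [(1R,3S,4R,5R)-3-(3-methoxy-4-pivaloyloxyphenyl)-2-oxabicyclo[3.1.0]hexan-4-yl]methyl acetate | COc1cc([C@H]2O[C@@H]3C[C@@H]3[C@@H]2COC(C)=O)ccc1OC(=O)C(C)(C)C | intermediate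
19 | N-iodosuccinimide | O=C1CCC(=O)N1I | starting material
20 | methanol | CO | starting material
21 | (2S,3R,4R)-3-(acetoxymethyl)-4-(iodomethyl)-2-(3-methoxy-4-pivaloyloxyphenyl)-3,4-dihydro-2H-furan-1-ium succinimidate (C5 oxocarbenium ion pair formed in the flask in step 9) | COc1cc([C@H]2[O+]=C[C@H](CI)[C@@H]2COC(C)=O)ccc1OC(=O)C(C)(C)C.O=C1CCC(=O)[N-]1 | intermediate
22 | 4-[(2S,3R,4R)-3-(acetoxymethyl)-4-(iodomethyl)-5-methoxyoxolan-2-yl]-2-methoxyphenyl 2,2-dimethylpropanoate (C5 anomers) | COc1cc([C@H]2OC(OC)[C@H](CI)[C@@H]2COC(C)=O)ccc1OC(=O)C(C)(C)C | intermediate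
23 | (2S,3R,4R)-3-(acetoxymethyl)-4-(iodomethyl)-2-(3-methoxy-4-pivaloyloxyphenyl)-3,4-dihydro-2H-furan-1-ium methoxytrifluoroborate (C5 oxocarbenium ion pair formed in the flask in step 10) | COc1cc([C@H]2[O+]=C[C@H](CI)[C@@H]2COC(C)=O)ccc1OC(=O)C(C)(C)C.CO[B-](F)(F)F | intermediate
24 | 4-[(2S,3R,4R)-3-(acetoxymethyl)-4-(iodomethyl)oxolan-2-yl]-2-methoxyphenyl 2,2-dimethylpropanoate | COc1cc([C@H]2OC[C@H](CI)[C@@H]2COC(C)=O)ccc1OC(=O)C(C)(C)C | intermediate
25 | 4-iodo-1,2-dimethoxybenzene | COc1ccc(I)cc1OC | starting material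
26 | 4-[(2S,3R,4R)-3-(acetoxymethyl)-4-(3,4-dimethoxybenzyl)oxolan-2-yl]-2-methoxyphenyl 2,2-dimethylpropanoate | COc1cc([C@H]2OC[C@H](Cc3ccc(OC)c(OC)c3)[C@@H]2COC(C)=O)ccc1OC(=O)C(C)(C)C | intermediate
27 | 4'-O-methyllariciresinol, 4-[(2S,3R,4R)-4-(3,4-dimethoxybenzyl)-3-(hydroxymethyl)oxolan-2-yl]-2-methoxyphenol | COc1cc([C@H]2OC[C@H](Cc3ccc(OC)c(OC)c3)[C@@H]2CO)ccc1O | target

**Totals**

Total step count: 12. Longest linear sequence: 11 steps (vanillin through steps 1 and 3–12; the boronate branch, step 2, joins at step 3 and is equally long).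

**Steps most likely to fail, with fallbacks**

Step 7. Facial discrimination may be incomplete, because delivery comes from a homoallylic rather than an allylic alkoxide while the C6 arm itself crowds the face it directs to; undirected attack anti to that arm would give the C4 epimer. The fallback sets C4 by substrate-controlled hydroboration instead. It sets out from iodide 24, carried through steps 8–10 as a mixture of C4 epimers. Elimination of HI with DBU in toluene at 90 °C erases C4 and should converge both epimers on the 4-methylideneoxolane F1. 9-BBN in THF should then add across the exocyclic alkene from the face away from the neighbouring C3 arm, putting hydrogen on C4 trans to C6 and boron on C7, to give the B-alkyl borane F2. This is not isolated but coupled with 4-bromoveratrole in a B-alkyl Suzuki–Miyaura reaction (PdCl2(dppf), K3PO4·H2O, DMF/THF, 50 °C). The route is rejoined at diester 26.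

Step 5. The catalyst may stall as an unreactive ruthenium alkoxycarbene formed at the vinyl ether, the terminal alkene may migrate, or the acid-labile 2-aryl enol ether may be lost on isolation. The fallback builds the enol ether by dehydration of a lactol and sets out from homoallylic alcohol 9. Hydroboration of the terminal alkene with 9-BBN gives the alkylborane F3, which is oxidised with NaBO3·4H2O to the 1,4-diol F4. Oxidation with catalytic 2,2,6,6-tetramethylpiperidin-1-oxyl and PhI(OAc)2 takes the primary alcohol through to the γ-lactone F5. i-Bu2AlH in CH2Cl2 at −78 °C reduces it to the lactol F6. MsCl and Et3N in CH2Cl2 (0 °C, then reflux) convert this to the anomeric mesylate F7, which eliminates in the flask. The route is rejoined at dihydrofuran 12.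

Step 11. Reductive dimerisation or hydrodehalogenation of the β-branched primary iodide may outrun oxidative addition of the electron-rich aryl iodide. The fallback separates the two events and sets out from iodide 24. Zinc insertion (Zn dust, LiCl, THF, 40 °C) gives the alkylzinc iodide F8. Negishi coupling with 4-bromoveratrole (Pd(OAc)2, 2-dicyclohexylphosphino-2',6'-dimethoxybiphenyl, THF, rt → 50 °C) then forms the C7–aryl bond. The route is rejoined at diester 26.

**Further compounds**

F1 | step 7 | 4-[(2S,3R)-3-(acetoxymethyl)-4-methylideneoxolan-2-yl]-2-methoxyphenyl 2,2-dimethylpropanoate | COc1cc([C@H]2OCC(=C)[C@@H]2COC(C)=O)ccc1OC(=O)C(C)(C)C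
F2 | step 7 | 4-[(2S,3R,4R)-3-(acetoxymethyl)-4-(9-borabicyclo[3.3.1]nonan-9-ylmethyl)oxolan-2-yl]-2-methoxyphenyl 2,2-dimethylpropanoate | COc1cc([C@H]2OC[C@H](CB3C4CCCC3CCC4)[C@@H]2COC(C)=O)ccc1OC(=O)C(C)(C)C
F3 | step 5 | 4-[(1S,2R)-4-(9-borabicyclo[3.3.1]nonan-9-yl)-2-{[tert-butyl(dimethyl)silyl]oxymethyl}-1-hydroxybutyl]-2-methoxyphenyl 2,2-dimethylpropanoate | COc1cc([C@@H](O)[C@@H](CO[Si](C)(C)C(C)(C)C)CCB2C3CCCC2CCC3)ccc1OC(=O)C(C)(C)C
F4 | step 5 | 4-[(1S,2R)-2-{[tert-butyl(dimethyl)silyl]oxymethyl}-1,4-dihydroxybutyl]-2-methoxyphenyl 2,2-dimethylpropanoate | COc1cc([C@@H](O)[C@@H](CO[Si](C)(C)C(C)(C)C)CCO)ccc1OC(=O)C(C)(C)C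
F5 | step 5 | 4-[(2S,3R)-3-{[tert-butyl(dimethyl)silyl]oxymethyl}-5-oxooxolan-2-yl]-2-methoxyphenyl 2,2-dimethylpropanoate | COc1cc([C@H]2OC(=O)C[C@@H]2CO[Si](C)(C)C(C)(C)C)ccc1OC(=O)C(C)(C)C
F6 | step 5 | 4-[(2S,3R)-3-{[tert-butyl(dimethyl)silyl]oxymethyl}-5-hydroxyoxolan-2-yl]-2-methoxyphenyl 2,2-dimethylpropanoate (C5 anomers) | COc1cc([C@H]2OC(O)C[C@@H]2CO[Si](C)(C)C(C)(C)C)ccc1OC(=O)C(C)(C)C
F7 | step 5 | 4-[(2S,3R)-3-{[tert-butyl(dimethyl)silyl]oxymethyl}-5-(methanesulfonyloxy)oxolan-2-yl]-2-methoxyphenyl 2,2-dimethylpropanoate (C5 anomers) | COc1cc([C@H]2OC(OS(C)(=O)=O)C[C@@H]2CO[Si](C)(C)C(C)(C)C)ccc1OC(=O)C(C)(C)C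
F8 | step 11 | {[(3R,4R,5S)-4-(acetoxymethyl)-5-(3-methoxy-4-pivaloyloxyphenyl)oxolan-3-yl]methyl}zinc iodide | COc1cc([C@H]2OC[C@H](C[Zn]I)[C@@H]2COC(C)=O)ccc1OC(=O)C(C)(C)C
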